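**Plan**

1. Retrosynthesis: the indane C1–C2 bond is cut first (closure of a diarylmethyl cation onto an ortho prenyl group, which also gives the isopropylidene). Next comes the bond from C1 to the benzodioxane ring (aryllithium plus phthalide carbonyl), then, inside the dioxane, the bond from the aryl oxygen to the CH carbon.
2. Enabling feature: the dioxane carbon that bears H and C(CH3)2OH is bonded to the aryl oxygen ortho to the indanyl group. Arranged as ArO–C(CH3)2–CH(OH)–CH2–OAr, the same atoms form a seven-membered 1,5-benzodioxepin-3-ol. A 1,2-shift of that aryl oxygen from the tertiary carbon to the carbinol carbon, through an aryloxiranium ion, contracts the ring to the dioxane, inverts the carbinol centre and leaves the tertiary alcohol outside the ring.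
3. Fragment A: creosol → bromophenol → Bargellini acid → six-membered lactone → CH2 insertion to the seven-membered ketone → CBS reduction → ring contraction to the bromo benzodioxane. Fragment B: 4-hydroxyphthalide → bromide → Stille prenylation → allyl ether.
4. Lithiated A adds to B and borohydride gives a diol; the indane ring closes last; deallylation and MnO2 oxidation give the salicylaldehyde.
5. Stereochemistry: the dioxane centre (S) comes from CBS reduction to the (R)-carbinol and its inversion in the contraction. The indane centre (R) is set in the cyclisation by the chiral counter-anion of a Brønsted acid.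

Key step: step 6

Remark: the face of the cation that the chiral acid of step 11 shields cannot be predicted with confidence; the catalyst enantiomer is chosen to deliver the (R) indane centre of 22.

**Route**

Step 1
Reactants: 1 2-methoxy-4-methylphenol (creosol)
Product: 2 2-bromo-6-methoxy-4-methylphenol
Conditions: Br2 (1.0 equiv), CH2Cl2, −10 °C
Reagents that add atoms: bromine, BrBr
Why: Electrophilic aromatic bromination; with the para position blocked, the free hydroxyl directs bromine to its one open ortho position, as in the bromination of vanillin.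

Step 2
Reactants: 2 2-bromo-6-methoxy-4-methylphenol
Product: 4 2-(2-bromo-6-methoxy-4-methylphenoxy)-2-methylpropanoic acid, via acyl chloride 3 (not isolated)
Conditions: acetone, CHCl3, NaOH (powder), 0 °C to reflux; then aq. HCl
Reagents that add atoms: acetone, CC(C)=O; chloroform, ClC(Cl)Cl; sodium hydroxide, [Na+].[OH-]
Why: Bargellini reaction: trichloromethide adds to acetone, the derived dichloro-oxirane is opened at its tertiary carbon by the phenoxide and acyl chloride 3 is hydrolysed; this is the standard access to α-aryloxyisobutyric acids of doubly ortho-substituted phenols.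

Step 3
Reactants: 4 2-(2-bromo-6-methoxy-4-methylphenoxy)-2-methylpropanoic acid
Product: 6 5-bromo-3,3,7-trimethyl-1,4-benzodioxin-2(3H)-one, via hydroxy acid 5 (not isolated)
Conditions: BBr3, CH2Cl2, −78 to 0 °C; then TsOH (cat.), toluene, reflux (Dean–Stark)
Reagents that add atoms: none
Why: Boron tribromide cleaves the aryl methyl ether by bromide attack at methyl (the tertiary ether next to the carboxyl group cannot ionise), and the freed phenol lactonises under acid to the six-membered aryl ester, helped by the gem-dimethyl group.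

Step 4
Reactants: 6 5-bromo-3,3,7-trimethyl-1,4-benzodioxin-2(3H)-one
Product: 8 9-bromo-2,2,7-trimethyl-2H-1,5-benzodioxepin-3(4H)-one, via chloromethyl ketone 7 (not isolated)
Conditions: ICH2Cl, MeLi·LiBr, THF, −78 °C; AcOH; then K2CO3, acetone, rt
Reagents that add atoms: chloroiodomethane, ClCI
Why: Ester-to-chloromethyl-ketone homologation with chloromethyllithium opens the aryl lactone to phenol 7, and carbonate closes the seven-membered ring by Williamson substitution at the α-chloro ketone (no α'-hydrogen, so no Favorskii path); the net result is a one-carbon ring expansion.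

Step 5
Reactants: 8 9-bromo-2,2,7-trimethyl-2H-1,5-benzodioxepin-3(4H)-one
Product: 9 (3R)-9-bromo-2,2,7-trimethyl-3,4-dihydro-2H-1,5-benzodioxepin-3-ol
Conditions: (S)-2-methyl-CBS-oxazaborolidine [(3aS)-1-methyl-3,3-diphenyltetrahydro-1H,3H-pyrrolo[1,2-c][1,3,2]oxazaborole] (10 mol%), BH3·SMe2, THF, −20 °C
Reagents that add atoms: none
Why: Corey–Bakshi–Shibata reduction: the quaternary O–C(CH3)2 side acts as the large group and the CH2 side as the small one, so the (S) catalyst should deliver hydride to give the (R)-carbinol.

Step 6
Reactants: 9 (3R)-9-bromo-2,2,7-trimethyl-3,4-dihydro-2H-1,5-benzodioxepin-3-ol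
Product: 12 2-[(2S)-8-bromo-6-methyl-2,3-dihydro-1,4-benzodioxin-2-yl]propan-2-ol, via triflate 10 (not isolated), via aryloxiranium ion 11 (not isolated)
Conditions: Tf2O (1.2 equiv), 2,6-di-tert-butyl-4-methylpyridine (3 equiv), CH2Cl2, −78 °C; then MeCN/H2O (4:1), −40 °C to rt
Reagents that add atoms: water, O (the oxygen of the tertiary hydroxyl); trifluoromethanesulfonic anhydride, O=S(=O)(OS(=O)(=O)C(F)(F)F)C(F)(F)F, which adds atoms to intermediate 10 only
Why: Proposed new method: triflation makes the C3 oxygen a leaving group, and the aryl ether oxygen O1 on the neighbouring quaternary carbon displaces it from the back to give aryloxiranium ion 11, whose C2–O1 bond is weak because C2 is tertiary; water opens the ion at C2 in an SN1-like way and leaves that carbon outside the ring as the tertiary carbinol. The closest known reaction type is the oxiranium-mediated contraction of tetrahydropyran-3-yl and 2,2-dimethylchroman-3-yl sulfonates (and of pyranoside 2-triflates) to tetrahydrofuranyl or dihydrobenzofuranyl carbinols; it has not been shown on a 1,5-benzodioxepine. The six-membered dioxane ring is closed in the first event by 3-exo-tet attack of O1 on C3, that is, by a 1,2-aryloxy shift. No new stereocentre is created: the carbinol carbon of 9 becomes C2 of the benzodioxane with inversion (R to S), because the only bond broken at it is broken by backside attack. The selectivity needed is migration of O1 rather than of O5, of a methyl group or of hydride, and substitution rather than loss of triflic acid; O1 is favoured because it leaves a tertiary carbon (O5 would leave a primary one) and is anti to the leaving group. The hindered base, the low temperature and the excess of water, which captures the cation as it forms, are meant to suppress elimination and shifts.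

Step 7
Reactants: 13 4-hydroxy-2-benzofuran-1(3H)-one (4-hydroxyphthalide)
Product: 14 7-bromo-4-hydroxy-2-benzofuran-1(3H)-one
Conditions: NBS (1.0 equiv), MeCN, 0 °C
Reagents that add atoms: N-bromosuccinimide, O=C1CCC(=O)N1Br
Why: Electrophilic bromination of the phenol para to the hydroxyl (the position next to the lactone carbonyl), the usual outcome for 3-hydroxybenzoyl compounds; ortho attack at C5 is the expected minor path.

Step 8
Reactants: 14 7-bromo-4-hydroxy-2-benzofuran-1(3H)-one; 15 tributyl(3-methylbut-2-en-1-yl)stannane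
Product: 16 4-hydroxy-7-(3-methylbut-2-en-1-yl)-2-benzofuran-1(3H)-one
Conditions: Pd(PPh3)4 (5 mol%), DMF, 90 °C
Reagents that add atoms: none
Why: Stille coupling of the aryl bromide, activated by the ortho carbonyl, with the prenylstannane, which transfers the allyl group through its unsubstituted terminus to give the linear prenyl arene.

Step 9
Reactants: 16 4-hydroxy-7-(3-methylbut-2-en-1-yl)-2-benzofuran-1(3H)-one
Product: 17 7-(3-methylbut-2-en-1-yl)-4-(prop-2-en-1-yloxy)-2-benzofuran-1(3H)-one
Conditions: allyl bromide, K2CO3, acetone, 50 °C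
Reagents that add atoms: allyl bromide, C=CCBr
Why: Williamson O-allylation; the allyl ether masks the phenol against the aryllithium of step 10 and against ortho-quinone methide formation from the hydroxymethyl phenol under the acid of step 11.

Step 10
Reactants: 12 2-[(2S)-8-bromo-6-methyl-2,3-dihydro-1,4-benzodioxin-2-yl]propan-2-ol; 17 7-(3-methylbut-2-en-1-yl)-4-(prop-2-en-1-yloxy)-2-benzofuran-1(3H)-one
Product: 20 2-[(2S)-8-{hydroxy[2-(hydroxymethyl)-6-(3-methylbut-2-en-1-yl)-3-(prop-2-en-1-yloxy)phenyl]methyl}-6-methyl-2,3-dihydro-1,4-benzodioxin-2-yl]propan-2-ol (both epimers at the diaryl carbinol), via aryllithium alkoxide 18 (not isolated), via lactol 19 (not isolated)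
Conditions: n-BuLi (2.1 equiv), THF, −78 °C; add 17, −78 to −20 °C; then MeOH, NaBH4, 0 °C to rt
Reagents that add atoms: none
Why: Deprotonation of the carbinol and bromine–lithium exchange give 18, which adds once to the lactone carbonyl (the lithium hemiketalate does not collapse in the cold), and borohydride reduces the ring-opened keto form of lactol 19, the usual entry to 1-arylphthalan precursors; the new carbinol centre is formed unselectively and is erased in step 11.

Step 11
Reactants: 20 the diol of step 10
Product: 22 2-[(2S)-8-[(1R)-7-(hydroxymethyl)-2-(propan-2-ylidene)-6-(prop-2-en-1-yloxy)-2,3-dihydro-1H-inden-1-yl]-6-methyl-2,3-dihydro-1,4-benzodioxin-2-yl]propan-2-ol, via phthalan 21 (not isolated)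
Conditions: the appropriate enantiomer of the N-triflylphosphoramide of 3,3'-bis(2,4,6-triisopropylphenyl)-1,1'-bi-2-naphthol [3,3'-(2,4,6-iPr3C6H2)2-BINOL–P(O)NHSO2CF3] (5 mol%), 4 Å molecular sieves, toluene, −20 °C
Reagents that add atoms: none
Why: Proposed new method: the strong chiral acid dehydrates 20 to phthalan 21 and reopens it to a 2-alkoxy-stabilised diarylmethyl cation that stays paired with the chiral phosphoramide anion, held over one face by hydrogen bonds to the freed hydroxymethyl group; the ortho prenyl alkene adds 5-exo-trig and the tertiary cation loses the ring proton at C2 to the anion, giving the tetrasubstituted isopropylidene; the new centre C1 is set by the counter-anion (catalyst control, the dioxane centre being remote); the closest known types are acid-mediated cation–olefin cyclisations of benzhydrols and chiral phosphoric acid or phosphoramide catalysed additions to diarylmethyl cations and ortho-quinone methides.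

Step 12
Reactants: 22 the allyl ether of step 11
Product: 23 2-[(2S)-8-[(1R)-6-hydroxy-7-(hydroxymethyl)-2-(propan-2-ylidene)-2,3-dihydro-1H-inden-1-yl]-6-methyl-2,3-dihydro-1,4-benzodioxin-2-yl]propan-2-ol
Conditions: Pd(PPh3)4 (5 mol%), morpholine, THF, rt
Reagents that add atoms: none
Why: Palladium-catalysed deallylation: the π-allyl complex formed from the aryl allyl ether is captured by morpholine, while the alcohols and the tetrasubstituted alkene are inert.

Step 13
Reactants: 23 the phenol diol of step 12
Product: 24 Diaporindene G, (3R)-5-hydroxy-3-[(3S)-3-(2-hydroxypropan-2-yl)-7-methyl-2,3-dihydro-1,4-benzodioxin-5-yl]-2-(propan-2-ylidene)-2,3-dihydro-1H-indene-4-carbaldehyde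
Conditions: MnO2 (excess), CH2Cl2, rt
Reagents that add atoms: none
Why: MnO2 oxidises only the benzylic primary alcohol (ortho-hydroxybenzyl alcohol to salicylaldehyde) and should leave the tertiary alcohol, the phenol, the alkene and both stereocentres untouched.

**Compound list**

1 | 2-methoxy-4-methylphenol (creosol) | COc1cc(C)ccc1O | starting material
2 | 2-bromo-6-methoxy-4-methylphenol | COc1cc(C)cc(Br)c1O | intermediate
3 | 2-(2-bromo-6-methoxy-4-methylphenoxy)-2-methylpropanoyl chloride | COc1cc(C)cc(Br)c1OC(C)(C)C(Cl)=O | intermediate (not isolated)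
4 | 2-(2-bromo-6-methoxy-4-methylphenoxy)-2-methylpropanoic acid | COc1cc(C)cc(Br)c1OC(C)(C)C(O)=O | intermediate
5 | 2-(2-bromo-6-hydroxy-4-methylphenoxy)-2-methylpropanoic acid | Cc1cc(O)c(OC(C)(C)C(O)=O)c(Br)c1 | intermediate (not isolated)
6 | 5-bromo-3,3,7-trimethyl-1,4-benzodioxin-2(3H)-one | CC1(C)Oc2c(Br)cc(C)cc2OC1=O | intermediate
7 | 3-(2-bromo-6-hydroxy-4-methylphenoxy)-1-chloro-3-methylbutan-2-one | CC(C)(Oc1c(Br)cc(C)cc1O)C(=O)CCl | intermediate (not isolated)
8 | 9-bromo-2,2,7-trimethyl-2H-1,5-benzodioxepin-3(4H)-one | CC1(C)Oc2c(Br)cc(C)cc2OCC1=O | intermediate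
9 | (3R)-9-bromo-2,2,7-trimethyl-3,4-dihydro-2H-1,5-benzodioxepin-3-ol | CC1(C)Oc2c(Br)cc(C)cc2OC[C@H]1O | intermediate
10 | (3R)-9-bromo-2,2,7-trimethyl-3,4-dihydro-2H-1,5-benzodioxepin-3-yl trifluoromethanesulfonate | CC1(C)Oc2c(Br)cc(C)cc2OC[C@H]1OS(=O)(=O)C(F)(F)F | intermediate (not isolated)
11 | aryloxiranium ion: the oxygen ortho to bromine bridges the C(CH3)2 carbon and the (S)-configured CH carbon, the dioxane ring being already closed | CC1(C)[O+]2c3c(Br)cc(C)cc3OC[C@@H]12 | intermediate (not isolated)
12 | 2-[(2S)-8-bromo-6-methyl-2,3-dihydro-1,4-benzodioxin-2-yl]propan-2-ol | Brc1cc(C)cc2c1O[C@H](C(C)(C)O)CO2 | intermediate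
13 | 4-hydroxy-2-benzofuran-1(3H)-one | O=C1OCc2c1cccc2O | starting material
14 | 7-bromo-4-hydroxy-2-benzofuran-1(3H)-one | O=C1OCc2c1c(Br)ccc2O | intermediate
15 | tributyl(3-methylbut-2-en-1-yl)stannane | CCCC[Sn](CCCC)(CCCC)CC=C(C)C | starting material
16 | 4-hydroxy-7-(3-methylbut-2-en-1-yl)-2-benzofuran-1(3H)-one | CC(C)=CCc1ccc(O)c2COC(=O)c12 | intermediate
17 | 7-(3-methylbut-2-en-1-yl)-4-(prop-2-en-1-yloxy)-2-benzofuran-1(3H)-one | CC(C)=CCc1ccc(OCC=C)c2COC(=O)c12 | intermediate
18 | lithium 2-[(2S)-8-lithio-6-methyl-2,3-dihydro-1,4-benzodioxin-2-yl]propan-2-olate | [Li]c1cc(C)cc2c1O[C@H](C(C)(C)O[Li])CO2 | intermediate (not isolated)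
19 | 1-[(3S)-3-(2-hydroxypropan-2-yl)-7-methyl-2,3-dihydro-1,4-benzodioxin-5-yl]-7-(3-methylbut-2-en-1-yl)-4-(prop-2-en-1-yloxy)-1,3-dihydro-2-benzofuran-1-ol (both epimers at the hemiketal carbon) | CC(C)=CCc1ccc(OCC=C)c2COC(O)(c3cc(C)cc4c3O[C@H](C(C)(C)O)CO4)c12 | intermediate (not isolated)
20 | 2-[(2S)-8-{hydroxy[2-(hydroxymethyl)-6-(3-methylbut-2-en-1-yl)-3-(prop-2-en-1-yloxy)phenyl]methyl}-6-methyl-2,3-dihydro-1,4-benzodioxin-2-yl]propan-2-ol (both epimers at the diaryl carbinol) | CC(C)=CCc1ccc(OCC=C)c(CO)c1C(O)c1cc(C)cc2c1O[C@H](C(C)(C)O)CO2 | intermediate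
21 | 2-[(2S)-6-methyl-8-[7-(3-methylbut-2-en-1-yl)-4-(prop-2-en-1-yloxy)-1,3-dihydro-2-benzofuran-1-yl]-2,3-dihydro-1,4-benzodioxin-2-yl]propan-2-ol (both epimers at the phthalan carbon) | CC(C)=CCc1ccc(OCC=C)c2COC(c3cc(C)cc4c3O[C@H](C(C)(C)O)CO4)c12 | intermediate (not isolated)
22 | 2-[(2S)-8-[(1R)-7-(hydroxymethyl)-2-(propan-2-ylidene)-6-(prop-2-en-1-yloxy)-2,3-dihydro-1H-inden-1-yl]-6-methyl-2,3-dihydro-1,4-benzodioxin-2-yl]propan-2-ol | CC(C)=C1Cc2ccc(OCC=C)c(CO)c2[C@@H]1c1cc(C)cc2c1O[C@H](C(C)(C)O)CO2 | intermediate
23 | 2-[(2S)-8-[(1R)-6-hydroxy-7-(hydroxymethyl)-2-(propan-2-ylidene)-2,3-dihydro-1H-inden-1-yl]-6-methyl-2,3-dihydro-1,4-benzodioxin-2-yl]propan-2-ol | CC(C)=C1Cc2ccc(O)c(CO)c2[C@@H]1c1cc(C)cc2c1O[C@H](C(C)(C)O)CO2 | intermediate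
24 | Diaporindene G, (3R)-5-hydroxy-3-[(3S)-3-(2-hydroxypropan-2-yl)-7-methyl-2,3-dihydro-1,4-benzodioxin-5-yl]-2-(propan-2-ylidene)-2,3-dihydro-1H-indene-4-carbaldehyde | CC(C)=C1Cc2ccc(O)c(C=O)c2[C@@H]1c1cc(C)cc2c1O[C@H](C(C)(C)O)CO2 | target

**Step count**

Total: 13 steps. Longest linear sequence: 10 steps (steps 1–6 and 10–13).

**Steps most likely to fail**

1. Step 11. The alkene may attack the planar diarylmethyl cation with poor facial selectivity, and the tertiary cation may lose a methyl proton or undergo a hydride shift instead of losing the ring proton. The fallback sets out from 20 and comes back at 22. The cyclisation is run with an achiral acid (Ca(NTf2)2 with n-Bu4NPF6, CH2Cl2), which is established cation–olefin chemistry and should give 22 together with its epimer at the indane carbon, 2-[(2S)-8-[(1S)-7-(hydroxymethyl)-2-(propan-2-ylidene)-6-(prop-2-en-1-yloxy)-2,3-dihydro-1H-inden-1-yl]-6-methyl-2,3-dihydro-1,4-benzodioxin-2-yl]propan-2-ol F1. Because the dioxane centre is fixed, the two are diastereomers and are separated by chromatography; catalyst control is given up for separation.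

2. Step 6. A methyl or hydride shift, or elimination of the triflate, may compete with the 1,2-shift of the aryl oxygen, and the cationic intermediate may lose a proton before water captures it. The fallback sets out from 2 and comes back at 12; it builds the six-membered ring directly and gives up the contraction. Demethylation of 2 with BBr3 gives 3-bromo-5-methylbenzene-1,2-diol F2. Commercial 3-methylbut-2-en-1-ol is epoxidised under Sharpless conditions (Ti(OiPr)4, D-(−)-diethyl tartrate, t-BuOOH) to [(2R)-3,3-dimethyloxiran-2-yl]methanol F3, which 3-nitrobenzenesulfonyl chloride converts into [(2R)-3,3-dimethyloxiran-2-yl]methyl 3-nitrobenzenesulfonate F4. The dianion of F2 (NaH, DMF) is alkylated by F4 at the oxygen remote from bromine, and the neighbouring phenoxide opens the epoxide 6-exo at the secondary carbon with inversion. This is the classical glycidyl sulfonate route to 2-substituted 1,4-benzodioxanes.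

3. Step 4. A second equivalent of the carbenoid may add to the liberated chloromethyl ketone, and the released phenoxide may react between molecules. The fallback sets out from 6 and comes back at 8. Lactone 6 is opened with dimethylsulfoxonium methylide (Me3S(O)I, KOt-Bu, THF) to the stable keto sulfoxonium ylide, dimethylsulfoxonium 3-(2-bromo-6-hydroxy-4-methylphenoxy)-3-methyl-2-oxobutylide F5. Catalytic [Ir(cod)Cl]2 then closes the seven-membered ring by carbene insertion into the phenol O–H bond.

**Further compounds**

F1 | step 11 | 2-[(2S)-8-[(1S)-7-(hydroxymethyl)-2-(propan-2-ylidene)-6-(prop-2-en-1-yloxy)-2,3-dihydro-1H-inden-1-yl]-6-methyl-2,3-dihydro-1,4-benzodioxin-2-yl]propan-2-ol | CC(C)=C1Cc2ccc(OCC=C)c(CO)c2[C@H]1c1cc(C)cc2c1O[C@H](C(C)(C)O)CO2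
F2 | step 6 | 3-bromo-5-methylbenzene-1,2-diol | Cc1cc(O)c(O)c(Br)c1
F3 | step 6 | [(2R)-3,3-dimethyloxiran-2-yl]methanol | CC1(C)O[C@@H]1CO
F4 | step 6 | [(2R)-3,3-dimethyloxiran-2-yl]methyl 3-nitrobenzenesulfonate | CC1(C)O[C@@H]1COS(=O)(=O)c1cccc([N+](=O)[O-])c1
F5 | step 4 | dimethylsulfoxonium 3-(2-bromo-6-hydroxy-4-methylphenoxy)-3-methyl-2-oxobutylide | CC(C)(Oc1c(Br)cc(C)cc1O)C(=O)C=S(C)(C)=O
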